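## Retrosynthetic overview

1. Target 22 ⇐ carbinol 21 (H2/Pd removes four O-benzyl groups and the benzylic C–OH) ⇐ ketone 20 ⇐ chalcone 18 + arylboronic acid 19 (Rh-catalysed asymmetric 1,4-addition sets the diarylmethine centre) ⇐ flavan aldehyde 14 + acetophenone 16 (Claisen–Schmidt); 14 ⇐ flavan 12 (C6 formylation).
2. Flavan 12 ⇐ 4H-chromene 11 (Ir-catalysed asymmetric hydrogenation sets C2) ⇐ flavylium salt 10 ⇐ 2-arylbenzofuran 7 by insertion of one CH unit between C2 and C3, which enlarges the furan ring to the pyrylium ring; 7 ⇐ 4-iodoresorcinol 4 + alkyne 3 (Sonogashira annulation).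
3. Enabling feature: in the pyran ring O1–C2–C3–C4–C4a–C8a, C3 is an unsubstituted CH2 between the O1- and aryl-bearing C2 and the benzylic C4. Excising C3 leaves the C2=C3 enol-ether bond of a benzofuran; the O1 lone pair and the C2 aryl group make that bond the carbene acceptor and stabilise the cation released when the fused chlorocyclopropane opens.
4. Ring order: furan ring (5-endo closure of O onto the alkyne) → enlarged to the benzopyrylium ring (key step) → reduced in two stages to the pyran ring; no other ring is built.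

Key step: step 5

Assumption: compounds 1, 4, 15 and 19 are taken as commercial; in steps 7 and 11 the ligand antipode is the one that delivers the stated face, to be assigned on a model substrate before material is committed.

## Route

Step 1
Reactants: 1 5-hydroxy-2-methoxybenzaldehyde
Product: 2 5-(benzyloxy)-2-methoxybenzaldehyde
Conditions: BnBr, K2CO3, DMF, 25 °C
Reagents that add atoms: benzyl bromide, BrCc1ccccc1
Why: Williamson ether synthesis on the only phenol; the benzyl ether should survive the basic, cationic and hydride steps and is removed in the final hydrogenolysis.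

Step 2
Reactants: 2 5-(benzyloxy)-2-methoxybenzaldehyde
Product: 3 4-(benzyloxy)-2-ethynyl-1-methoxybenzene
Conditions: Ohira–Bestmann reagent, K2CO3, MeOH, 0 → 25 °C
Reagents that add atoms: dimethyl (1-diazo-2-oxopropyl)phosphonate, COP(=O)(OC)C(=[N+]=[N-])C(C)=O
Why: Seyferth–Gilbert homologation in the Ohira–Bestmann variant (in-flask deacylation, Horner–Wadsworth–Emmons olefination, loss of N2 and 1,2-H shift) should convert the non-enolisable aryl aldehyde into the terminal alkyne.

Step 3
Reactants: 3 4-(benzyloxy)-2-ethynyl-1-methoxybenzene; 4 4-iodobenzene-1,3-diol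
Product: 6 2-[5-(benzyloxy)-2-methoxyphenyl]-1-benzofuran-6-ol, via alkynylresorcinol 5 (not isolated)
Conditions: PdCl2(PPh3)2 (3 mol%), CuI (5 mol%), Et3N, DMF, degassed, 25 → 80 °C
Reagents that add atoms: none
Why: Sonogashira coupling at the C–I bond followed by metal-promoted 5-endo-dig hydroalkoxylation by the ortho hydroxyl, the only one within reach of the alkyne, should give the 2-arylbenzofuran with the second hydroxyl at C6.

Step 4
Reactants: 6 2-[5-(benzyloxy)-2-methoxyphenyl]-1-benzofuran-6-ol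
Product: 7 6-(benzyloxy)-2-[5-(benzyloxy)-2-methoxyphenyl]-1-benzofuran
Conditions: BnBr, K2CO3, DMF, 50 °C
Reagents that add atoms: benzyl bromide, BrCc1ccccc1
Why: Williamson ether synthesis on the remaining phenol removes the only acidic proton before the strongly basic carbene step.

Step 5
Reactants: 7 6-(benzyloxy)-2-[5-(benzyloxy)-2-methoxyphenyl]-1-benzofuran
Product: 10 7-(benzyloxy)-2-[5-(benzyloxy)-2-methoxyphenyl]chromenylium tetrafluoroborate, via chlorocyclopropane adduct 8 (not isolated), via flavylium chloride 9 (not isolated)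
Conditions: NaHMDS (slow addition), CH2Cl2, pentane/THF, −40 → 20 °C; then HBF4·OEt2, Et2O, 0 °C, salt collected by filtration
Reagents that add atoms: dichloromethane, ClCCl; tetrafluoroboric acid (diethyl ether complex), [H+].F[B-](F)(F)F
Why: The chlorocarbenoid generated from CH2Cl2 adds as an electrophile across the O1-activated C2=C3 bond of the furan ring (concerted [2+1] cheletropic closure of the three-membered ring) to give chlorocyclopropane 8, whose ring-fusion bond is flanked by the O1 lone pair and the C2 aryl group. Loss of the endo chloride with disrotatory two-electron electrocyclic opening of that fusion bond (Woodward–Hoffmann–DePuy rule) turns the five-membered furan ring into the six-membered pyrylium ring O1–C2–C3–C4–C4a–C8a, the inserted CH becoming C3; the six-membered ring thus arises by ring opening of the fusion bond and not by a new closure, driven by release of cyclopropane strain and by the aromaticity of the benzopyrylium cation. The closest known reaction type is the Ciamician–Dennstedt-type halocarbene ring expansion of indoles and pyrroles to quinolines and pyridines and of benzofurans to 3-halochromenes. No stereocentre survives, since the product is a planar achiral cation; both chloride epimers of 8 are expected, only the one with chlorine syn to the furan ring bonds C2–O1 and C3–C3a can open, and the inert exo epimer should stay in the ether mother liquor when 10 precipitates. The step needs chemoselectivity for the furan C2=C3 bond over the four alkoxybenzene rings, which its enol-ether character and the low aromatic stabilisation of the furan ring should secure, and it needs a base that cannot add irreversibly to the cation, hence the hindered silylamide in place of an alkyllithium; any covalent chloride, amide or hydroxide adduct of the cation should revert to 10 on treatment with HBF4.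

Step 6
Reactants: 10 7-(benzyloxy)-2-[5-(benzyloxy)-2-methoxyphenyl]chromenylium tetrafluoroborate
Product: 11 7-(benzyloxy)-2-[5-(benzyloxy)-2-methoxyphenyl]-4H-chromene
Conditions: NaBH4, MeCN/THF, −20 → 0 °C; aq. NaHCO3 work-up
Reagents that add atoms: none
Why: Hydride addition to the flavylium cation should occur at the unhindered C4 terminus (C2 is shielded by the ortho-methoxyaryl group) and give the conjugated cyclic enol ether, which is kept away from acid.

Step 7
Reactants: 11 7-(benzyloxy)-2-[5-(benzyloxy)-2-methoxyphenyl]-4H-chromene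
Product: 12 (2S)-7-(benzyloxy)-2-[5-(benzyloxy)-2-methoxyphenyl]-3,4-dihydro-2H-chromene
Conditions: [Ir(cod)(L*)]BArF (1–2 mol%; L* = chiral phosphinooxazoline or pyridine–phosphinite P,N ligand), H2 (50 bar), CH2Cl2, 25 °C
Reagents that add atoms: none
Why: Iridium-catalysed asymmetric hydrogenation of a trisubstituted cyclic enol ether, the reaction type established for 2-aryl-4H-chromenes; the chiral P,N ligand (antipode chosen so that H2 adds to the C2 re face) sets C2 as S, and the homogeneous catalyst should leave the benzyl ethers intact.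

Step 8
Reactants: 12 (2S)-7-(benzyloxy)-2-[5-(benzyloxy)-2-methoxyphenyl]-3,4-dihydro-2H-chromene
Product: 14 (2S)-7-(benzyloxy)-2-[5-(benzyloxy)-2-methoxyphenyl]-3,4-dihydro-2H-chromene-6-carbaldehyde, via Vilsmeier iminium chloride 13 (not isolated)
Conditions: POCl3, DMF, 0 → 60 °C; then aq. NaOAc
Reagents that add atoms: N,N-dimethylformamide, CN(C)C=O; water, O
Why: Vilsmeier–Haack formylation; the 1,3-dioxygenated ring is by far the most nucleophilic arene and should react at C6 (para to O1, ortho to OBn) in preference to the doubly flanked C8, and the non-protic conditions should not ionise the C2–O1 bond.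

Step 9
Reactants: 15 1-(4-hydroxy-2-methoxyphenyl)ethan-1-one
Product: 16 1-[4-(benzyloxy)-2-methoxyphenyl]ethan-1-one
Conditions: BnBr, K2CO3, acetone, reflux
Reagents that add atoms: benzyl bromide, BrCc1ccccc1
Why: Williamson ether synthesis on the para phenol gives the methyl ketone partner with the same protecting group as the rest of the molecule.

Step 10
Reactants: 14 (2S)-7-(benzyloxy)-2-[5-(benzyloxy)-2-methoxyphenyl]-3,4-dihydro-2H-chromene-6-carbaldehyde; 16 1-[4-(benzyloxy)-2-methoxyphenyl]ethan-1-one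
Product: 18 (2E)-1-[4-(benzyloxy)-2-methoxyphenyl]-3-{(2S)-7-(benzyloxy)-2-[5-(benzyloxy)-2-methoxyphenyl]-3,4-dihydro-2H-chromen-6-yl}prop-2-en-1-one, via aldol adduct 17 (not isolated)
Conditions: KOH, EtOH/THF, 25 °C
Reagents that add atoms: none
Why: Claisen–Schmidt condensation of a non-enolisable aldehyde with a methyl ketone; E1cB dehydration of aldol 17 should give the (E)-enone, and the base cannot touch the C2 centre, which carries no acidic hydrogen.

Step 11
Reactants: 18 (2E)-1-[4-(benzyloxy)-2-methoxyphenyl]-3-{(2S)-7-(benzyloxy)-2-[5-(benzyloxy)-2-methoxyphenyl]-3,4-dihydro-2H-chromen-6-yl}prop-2-en-1-one; 19 [4-(benzyloxy)phenyl]boronic acid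
Product: 20 (3R)-1-[4-(benzyloxy)-2-methoxyphenyl]-3-[4-(benzyloxy)phenyl]-3-{(2S)-7-(benzyloxy)-2-[5-(benzyloxy)-2-methoxyphenyl]-3,4-dihydro-2H-chromen-6-yl}propan-1-one
Conditions: [RhCl(C2H4)2]2 (2.5 mol%), chiral bicyclic diene ligand (6 mol%), KOH (0.3 equiv), dioxane/H2O 10:1, 50 °C
Reagents that add atoms: none
Why: Hayashi–Miyaura rhodium-catalysed asymmetric conjugate addition of an arylboronic acid to a chalcone; the chiral diene ligand (antipode chosen to transfer the aryl group to the si face of C-β) sets the diarylmethine centre as R under catalyst control, the C2 centre being too remote to interfere.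

Step 12
Reactants: 20 (3R)-1-[4-(benzyloxy)-2-methoxyphenyl]-3-[4-(benzyloxy)phenyl]-3-{(2S)-7-(benzyloxy)-2-[5-(benzyloxy)-2-methoxyphenyl]-3,4-dihydro-2H-chromen-6-yl}propan-1-one
Product: 21 (1RS,3R)-1-[4-(benzyloxy)-2-methoxyphenyl]-3-[4-(benzyloxy)phenyl]-3-{(2S)-7-(benzyloxy)-2-[5-(benzyloxy)-2-methoxyphenyl]-3,4-dihydro-2H-chromen-6-yl}propan-1-ol
Conditions: NaBH4, THF/MeOH, 0 °C
Reagents that add atoms: none
Why: Borohydride reduction of the aryl ketone to the benzylic alcohol (the carbinol epimers are irrelevant, the centre is removed next) avoids the acidic ionic deoxygenations that would open the 2-arylchroman.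

Step 13
Reactants: 21 (1RS,3R)-1-[4-(benzyloxy)-2-methoxyphenyl]-3-[4-(benzyloxy)phenyl]-3-{(2S)-7-(benzyloxy)-2-[5-(benzyloxy)-2-methoxyphenyl]-3,4-dihydro-2H-chromen-6-yl}propan-1-ol
Product: 22 (2S)-6-[(1R)-3-(4-hydroxy-2-methoxyphenyl)-1-(4-hydroxyphenyl)propyl]-2-(5-hydroxy-2-methoxyphenyl)-3,4-dihydro-2H-chromen-7-ol
Conditions: H2 (1–3 bar), 10% Pd/C, EtOAc/MeOH, AcOH (5 vol%), 25 °C
Reagents that add atoms: none
Why: Palladium-catalysed hydrogenolysis should cleave the four benzyl ethers and the electron-rich secondary benzylic C–OH bond (activated by the ortho-methoxy and the liberated para-hydroxyl group), while the cyclic benzylic C2–O1 ether and both stereocentres, which carry no labile group, should persist under these mild conditions.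

## Compound list

1 | 5-hydroxy-2-methoxybenzaldehyde | O=Cc1cc(O)ccc1OC | starting material
2 | 5-(benzyloxy)-2-methoxybenzaldehyde | O=Cc1cc(OCc2ccccc2)ccc1OC | intermediate
3 | 4-(benzyloxy)-2-ethynyl-1-methoxybenzene | C#Cc1cc(OCc2ccccc2)ccc1OC | intermediate
4 | 4-iodobenzene-1,3-diol (4-iodoresorcinol) | Oc1ccc(I)c(O)c1 | starting material
5 | 4-{[5-(benzyloxy)-2-methoxyphenyl]ethynyl}benzene-1,3-diol | COc1ccc(OCc2ccccc2)cc1C#Cc1ccc(O)cc1O | intermediate
6 | 2-[5-(benzyloxy)-2-methoxyphenyl]-1-benzofuran-6-ol | COc1ccc(OCc2ccccc2)cc1-c1cc2ccc(O)cc2o1 | intermediate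
7 | 6-(benzyloxy)-2-[5-(benzyloxy)-2-methoxyphenyl]-1-benzofuran | COc1ccc(OCc2ccccc2)cc1-c1cc2ccc(OCc3ccccc3)cc2o1 | intermediate
8 | 4-(benzyloxy)-1a-[5-(benzyloxy)-2-methoxyphenyl]-1-chloro-1a,6b-dihydro-1H-cyclopropa[b][1]benzofuran (racemic, both chloride epimers) | ClC1C2c3ccc(OCc4ccccc4)cc3OC12c1cc(OCc2ccccc2)ccc1OC | intermediate
9 | 7-(benzyloxy)-2-[5-(benzyloxy)-2-methoxyphenyl]chromenylium chloride | [Cl-].COc1ccc(OCc2ccccc2)cc1-c1ccc2ccc(OCc3ccccc3)cc2[o+]1 | intermediate
10 | 7-(benzyloxy)-2-[5-(benzyloxy)-2-methoxyphenyl]chromenylium tetrafluoroborate | F[B-](F)(F)F.COc1ccc(OCc2ccccc2)cc1-c1ccc2ccc(OCc3ccccc3)cc2[o+]1 | intermediate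
11 | 7-(benzyloxy)-2-[5-(benzyloxy)-2-methoxyphenyl]-4H-chromene | COc1ccc(OCc2ccccc2)cc1C1=CCc2ccc(OCc3ccccc3)cc2O1 | intermediate
12 | (2S)-7-(benzyloxy)-2-[5-(benzyloxy)-2-methoxyphenyl]-3,4-dihydro-2H-chromene | c1cc2c(cc1OCc3ccccc3)O[C@H](c4cc(OCc5ccccc5)ccc4OC)CC2 | intermediate
13 | {(2S)-7-(benzyloxy)-2-[5-(benzyloxy)-2-methoxyphenyl]-3,4-dihydro-2H-chromen-6-yl}-N,N-dimethylmethaniminium chloride | [Cl-].C[N+](C)=Cc1cc2c(cc1OCc3ccccc3)O[C@H](c4cc(OCc5ccccc5)ccc4OC)CC2 | intermediate
14 | (2S)-7-(benzyloxy)-2-[5-(benzyloxy)-2-methoxyphenyl]-3,4-dihydro-2H-chromene-6-carbaldehyde | O=Cc1cc2c(cc1OCc3ccccc3)O[C@H](c4cc(OCc5ccccc5)ccc4OC)CC2 | intermediate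
15 | 1-(4-hydroxy-2-methoxyphenyl)ethan-1-one | CC(=O)c1ccc(O)cc1OC | starting material
16 | 1-[4-(benzyloxy)-2-methoxyphenyl]ethan-1-one | CC(=O)c1ccc(OCc2ccccc2)cc1OC | intermediate
17 | 1-[4-(benzyloxy)-2-methoxyphenyl]-3-{(2S)-7-(benzyloxy)-2-[5-(benzyloxy)-2-methoxyphenyl]-3,4-dihydro-2H-chromen-6-yl}-3-hydroxypropan-1-one (carbinol epimers) | COc1cc(OCc2ccccc2)ccc1C(=O)CC(O)c1cc2c(cc1OCc3ccccc3)O[C@H](c4cc(OCc5ccccc5)ccc4OC)CC2 | intermediate
18 | (2E)-1-[4-(benzyloxy)-2-methoxyphenyl]-3-{(2S)-7-(benzyloxy)-2-[5-(benzyloxy)-2-methoxyphenyl]-3,4-dihydro-2H-chromen-6-yl}prop-2-en-1-one | COc1cc(OCc2ccccc2)ccc1C(=O)/C=C/c1cc2c(cc1OCc3ccccc3)O[C@H](c4cc(OCc5ccccc5)ccc4OC)CC2 | intermediate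
19 | [4-(benzyloxy)phenyl]boronic acid | OB(O)c1ccc(OCc2ccccc2)cc1 | starting material
20 | (3R)-1-[4-(benzyloxy)-2-methoxyphenyl]-3-[4-(benzyloxy)phenyl]-3-{(2S)-7-(benzyloxy)-2-[5-(benzyloxy)-2-methoxyphenyl]-3,4-dihydro-2H-chromen-6-yl}propan-1-one | COc1cc(OCc2ccccc2)ccc1C(=O)C[C@H](c1ccc(OCc2ccccc2)cc1)c1cc2c(cc1OCc3ccccc3)O[C@H](c4cc(OCc5ccccc5)ccc4OC)CC2 | intermediate
21 | (1RS,3R)-1-[4-(benzyloxy)-2-methoxyphenyl]-3-[4-(benzyloxy)phenyl]-3-{(2S)-7-(benzyloxy)-2-[5-(benzyloxy)-2-methoxyphenyl]-3,4-dihydro-2H-chromen-6-yl}propan-1-ol | COc1cc(OCc2ccccc2)ccc1C(O)C[C@H](c1ccc(OCc2ccccc2)cc1)c1cc2c(cc1OCc3ccccc3)O[C@H](c4cc(OCc5ccccc5)ccc4OC)CC2 | intermediate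
22 | (2S)-6-[(1R)-3-(4-hydroxy-2-methoxyphenyl)-1-(4-hydroxyphenyl)propyl]-2-(5-hydroxy-2-methoxyphenyl)-3,4-dihydro-2H-chromen-7-ol | COc1cc(O)ccc1CC[C@H](c1ccc(O)cc1)c1cc2c(cc1O)O[C@H](c1cc(O)ccc1OC)CC2 | target

## Step count and risks

Total steps: 13. Longest linear sequence: 12 steps (steps 1–8 and 10–13, from compound 1).

Steps most likely to fail:

1. Step 5. Carbene transfer may be incomplete or unselective: the chlorocarbenoid may attack the alkoxybenzene rings, or addition may give mainly the exo-chloro epimer, which cannot open. The fallback sets out from 7 and uses the long-known dihalocarbene mode of the same ring expansion. Dibromocarbene (CHBr3, KOtBu, pentane, −20 → 25 °C) should give the gem-dibromocyclopropane F1, which always carries an endo bromide and should ionise to the 3-bromoflavylium bromide F2. After neutralisation with AcOH, NaBH4 in the same flask should give the 3-bromo-4H-chromene F3. Palladium-catalysed formate hydrodebromination (Pd(OAc)2, PPh3, HCO2Na, DMF, 60 °C) then comes back to the route at 11.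

2. Step 7. Enantioface discrimination may be eroded by the ortho-methoxy group on the C2 aryl ring, or the acidic cationic iridium hydride may hydrolyse or isomerise the enol ether. The fallback sets out from 11 and sets C2 by ketone reduction and invertive etherification. Mild aqueous acid (HCl, THF/H2O, 25 °C) should open the enol ether to the hydroxy ketone F4. Corey–Bakshi–Shibata reduction ((S)-Me-CBS, BH3·SMe2, THF, −20 °C) or Noyori-type transfer hydrogenation should give the (R)-carbinol F5. Mitsunobu cyclisation (PPh3, DIAD, THF, 0 °C) by the phenol with inversion comes back to the route at 12.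

3. Step 13. Hydrogenolysis may overrun into cleavage of the cyclic benzylic C2–O1 bond, or stall before the benzylic C–OH bond is broken. The fallback sets out from 21 and removes the hydroxyl by a radical path. Xanthate formation (NaH, CS2, then MeI, THF, 0 °C) should give the S-methyl xanthate F6. Barton–McCombie deoxygenation (Bu3SnH, AIBN, toluene, 80 °C) should give the tetrabenzyl ether F7. Neutral transfer hydrogenolysis (Pd(OH)2/C, cyclohexa-1,4-diene, EtOH/EtOAc, 25 °C), which now has only O-benzyl groups to remove, arrives at 22.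

## Further compounds

F1 | step 5 | 4-(benzyloxy)-1a-[5-(benzyloxy)-2-methoxyphenyl]-1,1-dibromo-1a,6b-dihydro-1H-cyclopropa[b][1]benzofuran (racemic) | BrC1(Br)C2c3ccc(OCc4ccccc4)cc3OC12c1cc(OCc2ccccc2)ccc1OC
F2 | step 5 | 7-(benzyloxy)-2-[5-(benzyloxy)-2-methoxyphenyl]-3-bromochromenylium bromide | [Br-].COc1ccc(OCc2ccccc2)cc1-c1[o+]c2cc(OCc3ccccc3)ccc2cc1Br
F3 | step 5 | 7-(benzyloxy)-2-[5-(benzyloxy)-2-methoxyphenyl]-3-bromo-4H-chromene | COc1ccc(OCc2ccccc2)cc1C1=C(Br)Cc2ccc(OCc3ccccc3)cc2O1
F4 | step 7 | 3-[4-(benzyloxy)-2-hydroxyphenyl]-1-[5-(benzyloxy)-2-methoxyphenyl]propan-1-one | COc1ccc(OCc2ccccc2)cc1C(=O)CCc1ccc(OCc2ccccc2)cc1O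
F5 | step 7 | (1R)-3-[4-(benzyloxy)-2-hydroxyphenyl]-1-[5-(benzyloxy)-2-methoxyphenyl]propan-1-ol | COc1ccc(OCc2ccccc2)cc1[C@H](O)CCc1ccc(OCc2ccccc2)cc1O
F6 | step 13 | O-[(1RS,3R)-1-[4-(benzyloxy)-2-methoxyphenyl]-3-[4-(benzyloxy)phenyl]-3-{(2S)-7-(benzyloxy)-2-[5-(benzyloxy)-2-methoxyphenyl]-3,4-dihydro-2H-chromen-6-yl}propyl] S-methyl carbonodithioate | COc1cc(OCc2ccccc2)ccc1C(OC(=S)SC)C[C@H](c1ccc(OCc2ccccc2)cc1)c1cc2c(cc1OCc3ccccc3)O[C@H](c4cc(OCc5ccccc5)ccc4OC)CC2
F7 | step 13 | (2S)-7-(benzyloxy)-2-[5-(benzyloxy)-2-methoxyphenyl]-6-{(1R)-3-[4-(benzyloxy)-2-methoxyphenyl]-1-[4-(benzyloxy)phenyl]propyl}-3,4-dihydro-2H-chromene | COc1cc(OCc2ccccc2)ccc1CC[C@H](c1ccc(OCc2ccccc2)cc1)c1cc2c(cc1OCc3ccccc3)O[C@H](c4cc(OCc5ccccc5)ccc4OC)CC2
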